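The data were generated by integration with constants of no real substance, and the scatter is random.

30.0 %: that is the number to carry from this flask, the partner surplus, meaning the coupling partner charged minus the second substrate charged, in percent of the starting material charged.

| flask | starting material | second substrate | coupling partner | free catalyst | temperature | remark | time |
|---|---|---|---|---|---|---|---|
| eta | 0.016 M | 0.016 M | 0.0208 M | 32 µM | 20 °C | the very flask that is asked about, followed so far |  |
| beta | 0.016 M | 0.016 M | 0.0208 M | 16 µM | 20 °C | run made earlier |  |
| flask | 0.016 M | 0.0160 M | 0.0208 M | 32 µM | 20 °C |  | 8.0 d |

- eta (time / h: target / %): 20.0: 35; 60.0: 28; 96.0: 25; 144: 19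
- beta (time / h: target / %): 10.0: 18; 20.0: 27; 30.0: 32; 40.0: 33

(standard deviation of a reading: 2 percentage points)

- larch: at 8.0 d add coupling partner, 100 % of the amount charged, then wait 4.0 d
- maple: change nothing and wait 4.0 d more
- cedar: at 8.0 d add free catalyst, 100 % of the amount charged, then wait 4.0 d
- oak: at 8.0 d raise the temperature by 15 K, then wait 4.0 d
- ash: at 8.0 d take out 90 % of the target then present, then wait 4.0 d

- target that was removed still counts
- additions bring no volume worth counting
- the earlier runs do not show what temperature does; that part of a forecast is a guess

- target, in percent of the starting material first charged, at 8.0 d
- which option adds most target ("none" when 2 percentage points or less is all one gets) (larch / maple / cedar / oak / ash / none)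
- target present, with what was taken out counted in, in percent of the starting material first charged, after larch
- target present, with what was taken out counted in, in percent of the starting material first charged, after maple

Is the catalyst dying? Count turnovers. At its first reading the eta run, which is this flask followed so far, holds 175 target per catalyst charged. The beta run at its last reading holds 330, twice as many, with half the catalyst. So the catalyst of the eta run had not reached any limit on turnovers at that reading.

Then what stops the target? My guess is the coupling partner, as limiting reagent: its 0.0208 M is less than the two substrates together. I also guess that second substrate takes one partner each, though no reading shows this.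

But the eta reading of 35 % stands above your surplus. Doesn't that sink it? No. The surplus is my ceiling for the target once second substrate has taken its partner, not a limit on the way. I guess that the target runs ahead early and gives partner back later, and by 144 h the reading of 19 % is below the surplus.

What do you commit to? The fall in this flask should flatten rather than run to zero, since the surplus is positive. Larch lifts the surplus to 160 %, which is more partner than there is starting material. So I expect larch to win and to carry the target past the peak reading.

The forecast gave 15 % now, larch as best, 30 % after larch and 9.7 % after maple, holding that “Formation seems to stop because something is used up, most likely the coupling partner”. My expectation for larch, past the peak reading of 35 %, is higher than its figure.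

The flask gives 18.7 % at 8.0 d, 55.9 % after larch and 16.7 % after maple. Larch gains 37 percentage points, the most of the options.

    coupling partner + catalyst intermediate A ⇌ free catalyst + target (K = 2.00, k = 6900 /M/h, Ea = 47.0 kJ/mol, ΔH = −17.0 kJ/mol)
    coupling partner + catalyst intermediate B → free catalyst + second product (k = 3900 /M/h, Ea = 47.0 kJ/mol)
    second substrate + free catalyst ⇌ catalyst intermediate B (K = 42.0 /M, k = 5600 /M/h, Ea = 43.0 kJ/mol, ΔH = −44.0 kJ/mol)
    starting material + free catalyst ⇌ catalyst intermediate A (K = 38.0 /M, k = 3500 /M/h, Ea = 42.0 kJ/mol, ΔH = −30.0 kJ/mol)
    (constants at 20 °C)

This flask ends the 8.0 d below the surplus of 30.0 %. Two ways back act together in holding it down: the one from catalyst intermediate A to starting material and free catalyst, and the one from free catalyst and target to coupling partner and catalyst intermediate A. The same run without the first gives 89.8 % at 8.0 d, and without the second 69.1 %, instead of 18.7 %. The neighbour flask with 0.083 M of coupling partner has a surplus of 419 %, more partner than starting material, so starting material should cap the target there. Computed, it holds 80.4 % at 192 h, with 65 % of its partner still free.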